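**Plan**

- Retrosynthesis: the two aryl O–CH3 bonds and both ketones (from carbinols) are cut first. Then come the C2′–C3′ bond of the long arm (aldehyde plus aryl-allyl barium), its C1′–C2′ bond (one-carbon Wittig homologation) and the CO–CH2 bond of the prenyl ketone (aldehyde plus prenylbarium). Last is the CH2–O bond of a cis-fused γ-lactone, which leads back to a carboxamide carrying a gem-dimethyl group.
- Forward: camphoric acid is trimmed to (R)-1,2,2-trimethylcyclopentane-1-carboxamide and an amidyl radical closes the lactone, the only ring made. The lactone carbonyl carbon then receives the prenyl unit, and the former methyl carbon is oxidised, extended by one carbon and joined to the aryl-allyl fragment. Oxidation and unmasking of the hydroquinone finish the route.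
- Enabling feature: ring C1 (methyl, acyl carbon) and ring C2 (methyl, CH2 arm cis to the acyl group) are C1 and C2 of camphoric acid with one of the two C2 methyl groups functionalised.
- Stereochemistry: C1 comes unchanged from (1R,3S)-camphoric acid. C2 becomes stereogenic in the lactonisation, where the cis ring fusion forces reaction of the methyl on the carboxamide face. The E alkene is set in the SN2′ opening of 2-methyl-2-vinyloxirane and kept in the barium step.

Key step: step 5

Remark: carbinol, lactol and enol-ether centres that end as carbonyl carbons are carried as mixtures and written without descriptor. The sodium salts of the lactols made before the barium additions are listed as intermediates.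

**Route**

Step 1
Reactants: 1 (1R,3S)-camphoric acid
Product: 2 (1R,3S)-3-(methoxycarbonyl)-1,2,2-trimethylcyclopentane-1-carboxylic acid
Conditions: MeOH, H2SO4 (cat.), reflux
Reagents that add atoms: methanol CO
Why: Fischer esterification should stop at the secondary carboxyl, because the C1 carboxyl sits on a quaternary carbon next to the gem-dimethyl carbon and does not reach the tetrahedral intermediate at a useful rate.

Step 2
Reactants: 2 (1R,3S)-3-(methoxycarbonyl)-1,2,2-trimethylcyclopentane-1-carboxylic acid
Product: 4 methyl (1S,3R)-3-carbamoyl-2,2,3-trimethylcyclopentane-1-carboxylate, via acid chloride 3 (not isolated)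
Conditions: (COCl)2, DMF (cat.), CH2Cl2, 0 °C → rt; concentrate; NH3 (0.5 M in dioxane), 0 °C → rt
Reagents that add atoms: oxalyl chloride ClC(=O)C(=O)Cl (chlorine of 3); ammonia N
Why: Vilsmeier-type activation with oxalyl chloride/DMF converts hindered tertiary acids to acid chlorides, and Schotten–Baumann-type acylation of ammonia then gives the primary amide while the methyl ester is untouched.

Step 3
Reactants: 4 methyl (1S,3R)-3-carbamoyl-2,2,3-trimethylcyclopentane-1-carboxylate
Product: 5 (1S,3R)-3-carbamoyl-2,2,3-trimethylcyclopentane-1-carboxylic acid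
Conditions: LiOH·H2O, THF/MeOH/H2O, 40 °C; then aq. HCl to pH 2, 0 °C
Reagents that add atoms: lithium hydroxide [Li+].[OH-]
Why: Saponification of the secondary methyl ester should be much faster than hydrolysis of the primary amide on the quaternary carbon, and any epimerisation at the ester carbon is harmless because that centre becomes CH2 in step 4.

Step 4
Reactants: 5 (1S,3R)-3-carbamoyl-2,2,3-trimethylcyclopentane-1-carboxylic acid
Product: 6 (1R)-1,2,2-trimethylcyclopentane-1-carboxamide
Conditions: 9-mesityl-10-phenylacridinium BF4 (5 mol %), (PhS)2 (10 mol %), i-Pr2NEt (20 mol %), CF3CH2OH, 450 nm LEDs, rt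
Reagents that add atoms: none
Why: Acridinium photoredox hydrodecarboxylation (carboxylate oxidation, loss of CO2, hydrogen transfer from thiophenol to the secondary radical) needs no electrophilic activation of the carboxyl, so the cis amide cannot close onto it to give an imide or isoimide.

Step 5
Reactants: 6 (1R)-1,2,2-trimethylcyclopentane-1-carboxamide
Product: 10 (1R,5S)-1,5-dimethyl-3-oxabicyclo[3.3.0]octan-2-one (cis-fused lactone), via N-iodoamide 7 (not isolated), via iodomethyl amide 8 (not isolated), via iminium lactone iodide 9 (not isolated)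
Conditions: t-BuOCl, I2, PhH, rt, dark; then hν (tungsten lamp), rt; then 1 M HCl, THF, rt
Reagents that add atoms: iodine II (iodine of 7, 8 and 9); water O (carbonyl oxygen of 10)
Why: tert-Butyl hypoiodite formed in the flask N-iodinates the amide, light breaks the N–I bond, and the amidyl radical takes a hydrogen atom from the C2 methyl group on its own face through a six-membered chair-like transition state (1,5-hydrogen atom transfer); the primary radical picks up iodine to give 8, the amide oxygen displaces iodide to give 9, and aqueous acid hydrolyses the C=N bond to the lactone. The closest known reaction type is the Hofmann–Löffler–Freytag-type photolysis of N-iodo primary carboxamides, which gives γ-lactones and has been used on angular methyl groups. The oxolane ring closes by 5-exo-tet O-alkylation, and the bicyclo[3.3.0] skeleton allows only a cis fusion. The new stereocentre (old C2, C5 of 10) is therefore controlled by C1 of camphoric acid: the methyl on the carboxamide face is the one functionalised and the other stays cis to the C1 methyl. The step needs site selectivity among the hydrogens on γ-carbons; the syn methyl is reached through an unstrained, nearly linear N···H···C arrangement, whereas the cis hydrogens at ring C3 and C4 would need a bridged bicyclo[2.2.1]-like transition state and the anti methyl points away from nitrogen.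

Step 6
Reactants: 10 (1R,5S)-1,5-dimethyl-3-oxabicyclo[3.3.0]octan-2-one
Product: 11 (1R,5S)-1,5-dimethyl-3-oxabicyclo[3.3.0]octan-2-ol (lactol; both anomers)
Conditions: DIBAL-H (1.1 equiv), CH2Cl2, −78 °C; Rochelle salt work-up
Reagents that add atoms: none
Why: Partial reduction of a lactone with DIBAL-H at −78 °C stops at the aluminium lactolate; the hydride is kept near one equivalent because over-reduction would give the achiral meso diol.

Step 7
Reactants: 11 (1R,5S)-1,5-dimethyl-3-oxabicyclo[3.3.0]octan-2-ol; 12 prenyl chloride (1-chloro-3-methylbut-2-ene)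
Product: 15 1-[(1R,2S)-2-(hydroxymethyl)-1,2-dimethylcyclopentyl]-4-methylpent-3-en-1-ol (both carbinol epimers), via sodium lactolate 13 (not isolated), via prenylbarium chloride 14 (not isolated)
Conditions: activated Ba (BaI2, Li, biphenyl, THF, rt); 12, −78 °C; then 13 (from 11, NaH, THF, 0 °C), −78 → −40 °C; H2O
Reagents that add atoms: sodium hydride [Na+].[H-] (sodium of 13); barium iodide [Ba+2].[I-].[I-] (barium of 14)
Why: γ,γ-Disubstituted allylbarium reagents add to aldehydes through their α-carbon, so the ring-opened lactolate should give the linear prenyl carbinol and not the reverse-prenyl isomer; the new carbinol centre is not controlled and is removed in step 16.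

Step 8
Reactants: 15 1-[(1R,2S)-2-(hydroxymethyl)-1,2-dimethylcyclopentyl]-4-methylpent-3-en-1-ol
Product: 16 (1S,5R)-1,5-dimethyl-4-(3-methylbut-2-en-1-yl)-3-oxabicyclo[3.3.0]octan-2-one (C4 epimers)
Conditions: TEMPO (20 mol %), PhI(OAc)2 (2.5 equiv), CH2Cl2, rt
Reagents that add atoms: none
Why: Nitroxyl-catalysed oxidation attacks the primary alcohol selectively, the hydroxy aldehyde closes to the lactol and is oxidised on to the γ-lactone (oxidative lactonisation of a 1,4-diol), which also masks the secondary carbinol as the ring oxygen.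

Step 9
Reactants: 16 (1S,5R)-1,5-dimethyl-4-(3-methylbut-2-en-1-yl)-3-oxabicyclo[3.3.0]octan-2-one
Product: 17 (1S,5R)-1,5-dimethyl-4-(3-methylbut-2-en-1-yl)-3-oxabicyclo[3.3.0]octan-2-ol (lactol; mixture of isomers)
Conditions: DIBAL-H (1.1 equiv), CH2Cl2, −78 °C; Rochelle salt work-up
Reagents that add atoms: none
Why: Partial lactone reduction with DIBAL-H as in step 6 puts the former methyl carbon at the aldehyde oxidation level, with the trisubstituted alkene inert to the hydride.

Step 10
Reactants: 17 (1S,5R)-1,5-dimethyl-4-(3-methylbut-2-en-1-yl)-3-oxabicyclo[3.3.0]octan-2-ol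
Product: 19 (4aR,7aR)-4a,7a-dimethyl-1-(3-methylbut-2-en-1-yl)octahydrocyclopenta[c]pyran-3-ol (six-membered lactol; mixture of isomers), via enol ether 18 (not isolated)
Conditions: Ph3P(CH2OMe)Cl (3 equiv), KOt-Bu, THF, 0 → 40 °C; then 2 M HCl, THF, rt
Reagents that add atoms: (methoxymethyl)triphenylphosphonium chloride COC[P+](c1ccccc1)(c1ccccc1)c1ccccc1.[Cl-]; water O
Why: Wittig methoxymethylenation of the ring-opened lactol followed by acid hydrolysis of the enol ether is the standard one-carbon aldehyde homologation, and the freed aldehyde is trapped by the carbinol on the C1 side chain as a six-membered lactol.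

Step 11
Reactants: 20 4-methoxy-2-methylphenol
Product: 21 2-bromo-4-methoxy-6-methylphenol
Conditions: NBS, i-Pr2NH (cat.), CH2Cl2, 0 °C
Reagents that add atoms: N-bromosuccinimide O=C1CCC(=O)N1Br
Why: Amine-catalysed electrophilic bromination of a phenol goes ortho to the hydroxyl, and with the para position and one ortho position blocked only C6 is open.

Step 12
Reactants: 21 2-bromo-4-methoxy-6-methylphenol
Product: 22 1-bromo-2,5-dimethoxy-3-methylbenzene
Conditions: MeI, K2CO3, acetone, reflux
Reagents that add atoms: iodomethane CI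
Why: Williamson etherification of the phenoxide gives a hydroquinone dimethyl ether that withstands the organometallic steps and can later be opened oxidatively.

Step 13
Reactants: 22 1-bromo-2,5-dimethoxy-3-methylbenzene; 23 2-methyl-2-vinyloxirane
Product: 25 (E)-4-(2,5-dimethoxy-3-methylphenyl)-2-methylbut-2-en-1-ol, via aryl Grignard reagent 24 (not isolated)
Conditions: Mg, THF, reflux; CuI (10 mol %), then 23, −30 → 0 °C; aqueous work-up
Reagents that add atoms: magnesium [Mg] (magnesium of 24)
Why: Copper-catalysed SN2′ opening of a vinyl oxirane by an aryl Grignard reagent delivers the aryl group to the vinyl terminus and should give mainly the E allylic alcohol, with the minor Z and direct-opening isomers removed by chromatography.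

Step 14
Reactants: 25 (E)-4-(2,5-dimethoxy-3-methylphenyl)-2-methylbut-2-en-1-ol
Product: 26 1-[(E)-4-chloro-3-methylbut-2-en-1-yl]-2,5-dimethoxy-3-methylbenzene
Conditions: PPh3, CCl4, reflux
Reagents that add atoms: tetrachloromethane ClC(Cl)(Cl)Cl
Why: The Appel reaction replaces a primary allylic hydroxyl by chloride through SN2 attack on the alkoxyphosphonium ion, without allylic transposition or loss of alkene geometry.

Step 15
Reactants: 19 (4aR,7aR)-4a,7a-dimethyl-1-(3-methylbut-2-en-1-yl)octahydrocyclopenta[c]pyran-3-ol; 26 1-[(E)-4-chloro-3-methylbut-2-en-1-yl]-2,5-dimethoxy-3-methylbenzene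
Product: 29 1-[(1R,2R)-2-[(E)-6-(2,5-dimethoxy-3-methylphenyl)-2-hydroxy-4-methylhex-4-en-1-yl]-1,2-dimethylcyclopentyl]-4-methylpent-3-en-1-ol (epimers at both carbinol carbons), via sodium lactolate 27 (not isolated), via allylbarium chloride 28 (not isolated)
Conditions: activated Ba (BaI2, Li, biphenyl, THF, rt); 26, −78 °C; then 27 (from 19, NaH, THF, 0 °C), −78 °C; H2O
Reagents that add atoms: sodium hydride [Na+].[H-] (sodium of 27); barium iodide [Ba+2].[I-].[I-] (barium of 28)
Why: Allylbarium reagents made at −78 °C keep their double-bond geometry and add to aldehydes at the α-carbon, so the ring-opened lactolate should give the homoallylic alcohol with the E trisubstituted alkene intact; both carbinol centres are oxidised in the next step.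

Step 16
Reactants: 29 1-[(1R,2R)-2-[(E)-6-(2,5-dimethoxy-3-methylphenyl)-2-hydroxy-4-methylhex-4-en-1-yl]-1,2-dimethylcyclopentyl]-4-methylpent-3-en-1-ol
Product: 30 1-[(1R,2R)-2-[(E)-6-(2,5-dimethoxy-3-methylphenyl)-4-methyl-2-oxohex-4-en-1-yl]-1,2-dimethylcyclopentyl]-4-methylpent-3-en-1-one
Conditions: Dess–Martin periodinane, NaHCO3, CH2Cl2, 0 °C → rt
Reagents that add atoms: none
Why: Buffered Dess–Martin oxidation turns both homoallylic carbinols into ketones under near-neutral conditions, which keeps the two β,γ-double bonds out of conjugation and leaves the quaternary stereocentres untouched.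

Step 17
Reactants: 30 1-[(1R,2R)-2-[(E)-6-(2,5-dimethoxy-3-methylphenyl)-4-methyl-2-oxohex-4-en-1-yl]-1,2-dimethylcyclopentyl]-4-methylpent-3-en-1-one
Product: 32 1-[(1R,2R)-2-[(E)-6-(2,5-dihydroxy-3-methylphenyl)-4-methyl-2-oxohex-4-en-1-yl]-1,2-dimethylcyclopentyl]-4-methylpent-3-en-1-one (CNP0294415.1), via quinone 31 (not isolated)
Conditions: CAN, MeCN/H2O, 0 °C; then aq. Na2S2O4, EtOAc, rt, under argon
Reagents that add atoms: water O
Why: Cerium(IV) oxidative demethylation of a hydroquinone dimethyl ether gives the p-quinone without touching isolated trisubstituted alkenes or ketones, and dithionite reduces the quinone to the hydroquinone under neutral conditions.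

**Compound list**

1 | (1R,3S)-camphoric acid | OC(=O)[C@]1(C)CC[C@H](C(=O)O)C1(C)C | starting material
2 | (1R,3S)-3-(methoxycarbonyl)-1,2,2-trimethylcyclopentane-1-carboxylic acid | OC(=O)[C@]1(C)CC[C@H](C(=O)OC)C1(C)C | intermediate
3 | methyl (1S,3R)-3-(chlorocarbonyl)-2,2,3-trimethylcyclopentane-1-carboxylate | ClC(=O)[C@]1(C)CC[C@H](C(=O)OC)C1(C)C | intermediate
4 | methyl (1S,3R)-3-carbamoyl-2,2,3-trimethylcyclopentane-1-carboxylate | NC(=O)[C@]1(C)CC[C@H](C(=O)OC)C1(C)C | intermediate
5 | (1S,3R)-3-carbamoyl-2,2,3-trimethylcyclopentane-1-carboxylic acid | NC(=O)[C@]1(C)CC[C@H](C(=O)O)C1(C)C | intermediate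
6 | (1R)-1,2,2-trimethylcyclopentane-1-carboxamide | NC(=O)[C@]1(C)CCCC1(C)C | intermediate
7 | (1R)-N-iodo-1,2,2-trimethylcyclopentane-1-carboxamide | INC(=O)[C@]1(C)CCCC1(C)C | intermediate
8 | (1R,2S)-2-(iodomethyl)-1,2-dimethylcyclopentane-1-carboxamide | NC(=O)[C@]1(C)CCC[C@]1(C)CI | intermediate
9 | (1R,5S)-1,5-dimethyl-3-oxabicyclo[3.3.0]octan-2-iminium iodide | [NH2+]=C1[C@]2(C)CCC[C@]2(C)CO1.[I-] | intermediate
10 | (1R,5S)-1,5-dimethyl-3-oxabicyclo[3.3.0]octan-2-one | O=C1[C@]2(C)CCC[C@]2(C)CO1 | intermediate
11 | (1R,5S)-1,5-dimethyl-3-oxabicyclo[3.3.0]octan-2-ol | OC1[C@]2(C)CCC[C@]2(C)CO1 | intermediate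
12 | prenyl chloride | CC(C)=CCCl | starting material
13 | sodium (1R,5S)-1,5-dimethyl-3-oxabicyclo[3.3.0]octan-2-olate | [Na+].[O-]C1[C@]2(C)CCC[C@]2(C)CO1 | intermediate
14 | prenylbarium chloride | CC(C)=CC[Ba]Cl | intermediate
15 | 1-[(1R,2S)-2-(hydroxymethyl)-1,2-dimethylcyclopentyl]-4-methylpent-3-en-1-ol | CC(C)=CCC(O)[C@]1(C)CCC[C@]1(C)CO | intermediate
16 | (1S,5R)-1,5-dimethyl-4-(3-methylbut-2-en-1-yl)-3-oxabicyclo[3.3.0]octan-2-one | CC(C)=CCC1[C@]2(C)CCC[C@]2(C)C(=O)O1 | intermediate
17 | (1S,5R)-1,5-dimethyl-4-(3-methylbut-2-en-1-yl)-3-oxabicyclo[3.3.0]octan-2-ol | CC(C)=CCC1[C@]2(C)CCC[C@]2(C)C(O)O1 | intermediate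
18 | 1-[(1R,2R)-2-(2-methoxyethenyl)-1,2-dimethylcyclopentyl]-4-methylpent-3-en-1-ol | CC(C)=CCC(O)[C@]1(C)CCC[C@]1(C)C=COC | intermediate
19 | (4aR,7aR)-4a,7a-dimethyl-1-(3-methylbut-2-en-1-yl)octahydrocyclopenta[c]pyran-3-ol | CC(C)=CCC1[C@]2(C)CCC[C@]2(C)CC(O)O1 | intermediate
20 | 4-methoxy-2-methylphenol | COc1ccc(O)c(C)c1 | starting material
21 | 2-bromo-4-methoxy-6-methylphenol | COc1cc(C)c(O)c(Br)c1 | intermediate
22 | 1-bromo-2,5-dimethoxy-3-methylbenzene | COc1cc(C)c(OC)c(Br)c1 | intermediate
23 | 2-methyl-2-vinyloxirane | CC1(C=C)CO1 | starting material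
24 | (2,5-dimethoxy-3-methylphenyl)magnesium bromide | COc1cc(C)c(OC)c([Mg]Br)c1 | intermediate
25 | (E)-4-(2,5-dimethoxy-3-methylphenyl)-2-methylbut-2-en-1-ol | OC/C(C)=C/Cc1cc(OC)cc(C)c1OC | intermediate
26 | 1-[(E)-4-chloro-3-methylbut-2-en-1-yl]-2,5-dimethoxy-3-methylbenzene | ClC/C(C)=C/Cc1cc(OC)cc(C)c1OC | intermediate
27 | sodium (4aR,7aR)-4a,7a-dimethyl-1-(3-methylbut-2-en-1-yl)octahydrocyclopenta[c]pyran-3-olate | CC(C)=CCC1[C@]2(C)CCC[C@]2(C)CC([O-])O1.[Na+] | intermediate
28 | [(E)-4-(2,5-dimethoxy-3-methylphenyl)-2-methylbut-2-en-1-yl]barium chloride | Cl[Ba]C/C(C)=C/Cc1cc(OC)cc(C)c1OC | intermediate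
29 | 1-[(1R,2R)-2-[(E)-6-(2,5-dimethoxy-3-methylphenyl)-2-hydroxy-4-methylhex-4-en-1-yl]-1,2-dimethylcyclopentyl]-4-methylpent-3-en-1-ol | CC(C)=CCC(O)[C@]1(C)CCC[C@]1(C)CC(O)C/C(C)=C/Cc1cc(OC)cc(C)c1OC | intermediate
30 | 1-[(1R,2R)-2-[(E)-6-(2,5-dimethoxy-3-methylphenyl)-4-methyl-2-oxohex-4-en-1-yl]-1,2-dimethylcyclopentyl]-4-methylpent-3-en-1-one | CC(C)=CCC(=O)[C@]1(C)CCC[C@]1(C)CC(=O)C/C(C)=C/Cc1cc(OC)cc(C)c1OC | intermediate
31 | 2-[(E)-6-[(1R,2R)-1,2-dimethyl-2-(4-methylpent-3-enoyl)cyclopentyl]-3-methyl-5-oxohex-2-en-1-yl]-6-methyl-1,4-benzoquinone | CC(C)=CCC(=O)[C@]1(C)CCC[C@]1(C)CC(=O)C/C(C)=C/CC1=CC(=O)C=C(C)C1=O | intermediate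
32 | 1-[(1R,2R)-2-[(E)-6-(2,5-dihydroxy-3-methylphenyl)-4-methyl-2-oxohex-4-en-1-yl]-1,2-dimethylcyclopentyl]-4-methylpent-3-en-1-one | CC(C)=CCC(=O)[C@]1(C)CCC[C@]1(C)CC(=O)C/C(C)=C/Cc1cc(O)cc(C)c1O | target

**Step count**

Total: 17 steps. Longest linear sequence: 13 steps (steps 1–10 and 15–17, from camphoric acid). The aryl-allyl chloride 26 takes 4 steps (11–14).

**Steps most likely to fail**

Step 5. The radical chain may break down on this hindered amide, hydrogen may be abstracted in part from the ring methylenes, and ring closure at the neopentyl iodide may be slow enough for the N-iodoamide to decompose by other paths. The fallback changes the nitrogen substituent and the halogen and keeps the same 1,5-hydrogen transfer and the same CH2–O bond. It sets out from acid chloride 3, which would be quenched with tert-butylamine in place of ammonia to give methyl (1S,3R)-3-(tert-butylcarbamoyl)-2,2,3-trimethylcyclopentane-1-carboxylate F1. Saponification as in step 3 gives (1S,3R)-3-(tert-butylcarbamoyl)-2,2,3-trimethylcyclopentane-1-carboxylic acid F2, and hydrodecarboxylation as in step 4 gives (1R)-N-tert-butyl-1,2,2-trimethylcyclopentane-1-carboxamide F3. N-Chlorination with t-BuOCl gives (1R)-N-tert-butyl-N-chloro-1,2,2-trimethylcyclopentane-1-carboxamide F4. Photolysis of F4, the N-chloro-N-tert-butylamide form of the Hofmann–Löffler–Freytag rearrangement, moves chlorine to the syn methyl and gives (1R,2S)-N-tert-butyl-2-(chloromethyl)-1,2-dimethylcyclopentane-1-carboxamide F5. Heating F5 in aqueous dioxane closes the iminolactone through oxygen and hydrolyses it, returning to the route at lactone 10.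

Step 15. Ring opening of the lactolate may be too slow at −78 °C, and warming lets the allylbarium lose its geometry and α-selectivity. Proton transfer from the benzylic-allylic CH2 to the allyl anion, or Wurtz coupling during metalation, may also consume the reagent. The fallback replaces the barium reagent by a sulfone-stabilised carbanion, which is stable at higher temperature and alkylates at its α-carbon. It sets out from chloride 26, which with sodium benzenesulfinate in DMF gives 1-[(E)-4-(benzenesulfonyl)-3-methylbut-2-en-1-yl]-2,5-dimethoxy-3-methylbenzene F6. Lithiation of F6 with n-BuLi at −78 °C and addition to lactol 19 (excess anion, −78 → 0 °C) gives 1-[(1R,2R)-2-[(E)-3-(benzenesulfonyl)-6-(2,5-dimethoxy-3-methylphenyl)-2-hydroxy-4-methylhex-4-en-1-yl]-1,2-dimethylcyclopentyl]-4-methylpent-3-en-1-ol F7. Buffered Dess–Martin oxidation of both carbinols gives 1-[(1R,2R)-2-[(E)-3-(benzenesulfonyl)-6-(2,5-dimethoxy-3-methylphenyl)-4-methyl-2-oxohex-4-en-1-yl]-1,2-dimethylcyclopentyl]-4-methylpent-3-en-1-one F8. Reductive desulfonylation of this β-keto sulfone with SmI2 in THF/MeOH at −78 °C returns to the route at diketone 30.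

Step 7. The doubly neopentyl lactolate may open too slowly for addition at low temperature, and part of the reagent may attack through its γ-carbon to give the reverse-prenyl carbinol. Prolonged exposure of the open alkoxy aldehyde to base could also erode the enantiomeric purity, because an intramolecular hydride shift from the CH2O− group to the aldehyde exchanges the two arms and gives the mirror image. The fallback avoids a substituted allyl metal. It sets out from lactol 11, which with allylmagnesium bromide in THF at 0 °C → rt (a reagent without a regiochemical choice, known to add readily to lactols) gives 1-[(1R,2S)-2-(hydroxymethyl)-1,2-dimethylcyclopentyl]but-3-en-1-ol F9. Cross-metathesis of F9 with 2-methylbut-2-ene (second-generation Grubbs catalyst, CH2Cl2, 40 °C) turns the terminal alkene into the prenyl group and returns to the route at diol 15.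

**Further compounds**

F1 | step 5 | methyl (1S,3R)-3-(tert-butylcarbamoyl)-2,2,3-trimethylcyclopentane-1-carboxylate | CC(C)(C)NC(=O)[C@]1(C)CC[C@H](C(=O)OC)C1(C)C
F2 | step 5 | (1S,3R)-3-(tert-butylcarbamoyl)-2,2,3-trimethylcyclopentane-1-carboxylic acid | CC(C)(C)NC(=O)[C@]1(C)CC[C@H](C(=O)O)C1(C)C
F3 | step 5 | (1R)-N-tert-butyl-1,2,2-trimethylcyclopentane-1-carboxamide | CC(C)(C)NC(=O)[C@]1(C)CCCC1(C)C
F4 | step 5 | (1R)-N-tert-butyl-N-chloro-1,2,2-trimethylcyclopentane-1-carboxamide | CC(C)(C)N(Cl)C(=O)[C@]1(C)CCCC1(C)C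
F5 | step 5 | (1R,2S)-N-tert-butyl-2-(chloromethyl)-1,2-dimethylcyclopentane-1-carboxamide | CC(C)(C)NC(=O)[C@]1(C)CCC[C@]1(C)CCl
F6 | step 15 | 1-[(E)-4-(benzenesulfonyl)-3-methylbut-2-en-1-yl]-2,5-dimethoxy-3-methylbenzene | O=S(=O)(C/C(C)=C/Cc1cc(OC)cc(C)c1OC)c1ccccc1
F7 | step 15 | 1-[(1R,2R)-2-[(E)-3-(benzenesulfonyl)-6-(2,5-dimethoxy-3-methylphenyl)-2-hydroxy-4-methylhex-4-en-1-yl]-1,2-dimethylcyclopentyl]-4-methylpent-3-en-1-ol | CC(C)=CCC(O)[C@]1(C)CCC[C@]1(C)CC(O)C(/C(C)=C/Cc1cc(OC)cc(C)c1OC)S(=O)(=O)c1ccccc1
F8 | step 15 | 1-[(1R,2R)-2-[(E)-3-(benzenesulfonyl)-6-(2,5-dimethoxy-3-methylphenyl)-4-methyl-2-oxohex-4-en-1-yl]-1,2-dimethylcyclopentyl]-4-methylpent-3-en-1-one | CC(C)=CCC(=O)[C@]1(C)CCC[C@]1(C)CC(=O)C(/C(C)=C/Cc1cc(OC)cc(C)c1OC)S(=O)(=O)c1ccccc1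
F9 | step 7 | 1-[(1R,2S)-2-(hydroxymethyl)-1,2-dimethylcyclopentyl]but-3-en-1-ol | C=CCC(O)[C@]1(C)CCC[C@]1(C)CO
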